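## Analysis of the target

The target is a germacranolide (germacrane numbering C1–C15 is used throughout) in which an ether oxygen joins C7 and C10 of the cyclodecane. This gives a tetrahydrofuran (O, C7, C8, C9, C10) bridged by a nine-membered oxonane (O, C7, C6, C5, C4, C3, C2, C1, C10), with the α-methylene-γ-lactone (C6, C7, C11, C12, O) spiro-joined at C7. There are six stereocentres: C4 (R), C5 (S), C6 (R), C7 (S), C8 (S) and C10 (R). C6 and C1 must leave the tetrahydrofuran from the same face; C11, the C8 ester oxygen and the C10 methyl lie on the other face; the epoxide oxygen is on the same side of the medium ring as the C6 oxygen. The epoxide carries C3 and C6 cis, so it stems from a Z-configured trisubstituted C4=C5 alkene. Sensitive groups are two Michael acceptors (exo-methylene lactone, methacrylate), an acid-labile trisubstituted epoxide and, in any intermediate with a C8 ketone, a C6 oxygen β to the carbonyl that is prone to elimination or retro-aldol cleavage. The hard part is the bridged medium ring around the fully substituted C7, which carries the ether oxygen, C11 and two ring carbons, next to the quaternary ether carbon C10. The strategy rests on the array O–C7–C6–C5=C4 inside the oxonane: an O–C7 bond, a C6–C7 bond and a double bond two atoms further on are what a [2,3]-sigmatropic shift of an oxonium ylide leaves behind, so reconnecting O to C4 and cutting O–C7 and C6–C7 reduces both rings to a tetrahydropyran (O, C10, C1, C2, C3, C4).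

## Retrosynthetic reasoning

**Late oxidation state changes (35 ⇒ 34 ⇒ 33 ⇒ 30).** The C1 ketone is revealed last from silyl ether 33 via alcohol 34. A free C1 ketone would offer a carbonyl oxygen to both carbenoids of the route and an enolisable position during lactone methylenation. The exo-methylene group is cut back to the saturated lactone 30; a Mannich/elimination sequence adds C13 without touching the ester.

**Lactone ring (30 ⇒ 29).** The C7–C11 bond is cut, leaving C6-bound diazoacetate 29 and a C7–H bond. A base-mediated alkylation of a C8 ketone was rejected: C7 is a bridgehead and would enolise less readily than C9, and any C7 enolate has the C6 acyloxy group in the β-position and would eliminate it. Carbenoid insertion needs no enolate. The C7–H bond is tertiary, activated by the ring oxygen and 1,5 to the carbene carbon, and insertion occurs with retention, so C11 must take the exocyclic position that H7 held.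

**Two esters (29 ⇒ 28 ⇒ 26 ⇒ 24).** The diazoacetate comes from bromoacetate 28 (acylation with 27), and the C8 methacrylate of 26 from diol 24 and anhydride 25. The ester is placed on O8 first because that hydroxyl is the less hindered and less deactivated of the two.

**Epoxide and C8 carbinol (24 ⇒ 23 ⇒ 22).** Both are derived from the free C6 hydroxyl. It directs epoxidation of the Z alkene to the face required, and it delivers hydride to the C8 ketone of 22 from the only face it can reach, the face that carries C6. The C6 oxygen must therefore survive the ring-forming step as an ether that can be removed under neutral conditions, hence the PMB group of 21.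

**Key disconnection (21 ⇒ 19).** O–C7 and C6–C7 are cut and O–C4 is re-formed. This is the retron of an oxonium ylide [2,3]-shift and leads to diazoketone 19, a tetrahydropyran with an (E)-alkoxyvinyl group at C4 and a diazoacetonyl arm at C10, cis to each other. Two rings, two skeletal bonds and the stereocentres C6 and C7 come from one step, and no medium ring has to be closed end to end.

**Diazoketone arm and enol ether (19 ⇒ 17 ⇒ 16 ⇒ 14 ⇒ 12).** The diazoketone is made from acid 17, which comes from primary alcohol 16 and thus from the terminal alkene of 14 by hydroboration. The geometrically pure (E)-enol ether is cut at the vinyl C–O bond to (E)-alkenyl iodide 12 and alcohol 13; a stereoretentive copper coupling avoids the E/Z mixtures of alkoxymethylene Wittig reagents.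

**Pyran ring (12 ⇒ 11 ⇒ 10).** The O–C10 bond is cut to hydroxy vinyl-epoxide 10. A plain epoxy alcohol of this type would close mainly 5-exo. The vinyl group on C10 turns the closure to 6-endo with inversion at C10, and it also supplies C9 and C8.

**Acyclic chain (10 ⇒ 8 ⇒ 7 ⇒ 6 ⇒ 4 ⇒ 3 ⇒ 2 ⇒ 1).** The vinyl epoxide comes from epoxy aldehyde 8. The iodoalkene of 7 is made from aldehyde 6 at the one stage (epoxy alcohol 4) where the vinyl group of the terpene is the only alkene, so that no two vinyl groups ever have to be told apart. Epoxy alcohol 4 comes from allylic alcohol 3 by reagent-controlled epoxidation, and 3 from silyl-protected (R)-linalool 2, whose carbinol carbon becomes C4 of 19.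

## Alternatives that were turned down

**Alternative 1:** The lactone C6–O bond is made last. Primary amide A2, which has a C6 methylene, is converted into lactone A1: an amidyl radical (hypervalent iodine oxidant, light) abstracts the allylic C6 hydrogen in a 1,5-shift, the allyl radical is oxidised, the amide oxygen closes on C6 and the iminolactone is hydrolysed (Hofmann–Löffler–Freytag type).
- For: no protecting group at C6, and C11, C13 and the C8 ester are already in place, so the endgame after the key step is shorter than in the chosen route. On that point it is stronger.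
- Against: the C6 radical is delocalised over C4–C6, so oxygen can enter at C4 and the Z geometry of C4=C5 can be lost. The electron-rich alkene and the C1 ketone are exposed to iodine electrophiles. Without a free C6 hydroxyl the later epoxidation has no directing group.
- Comparison: the alternative does not say how the bridged oxonene and the quaternary C7 are reached. The chosen route sets C6 and C7 in the ring-forming step and uses the C6 hydroxyl twice afterwards.

**Alternative 2:** The C4=C5 bond is cut to the ten-membered cyclic sulfone A4 (sulfur between C4 and C5). A Ramberg–Bäcklund reaction with in-situ α-halogenation extrudes SO2 and contracts the ring to the Z-oxonene A3.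
- For: a ten-membered thioether ring closes more easily than a nine-membered ether, and ring contraction fixes both the position and the cis geometry of the alkene. That geometric control is more certain than in the chosen ylide step.
- Against: the alkene is trisubstituted, so one α-carbon (C4) is tertiary and halogenates slowly, while the other (C5) is β to the C6 ether and its carbanion can expel it. The key step creates no stereocentre; the tetrahydrofuran with C6, C7, C8 and C10 must be built beforehand under four protecting groups.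
- Comparison: the chosen route trades the certainty of the alkene geometry for two rings and two stereocentres in one step from a terpene-derived pyran.

**Alternative 3:** O–C7, C11–C12 and C12–O are cut together. In cyclodecane diol A6 the C10 hydroxyl attacks the exocyclic C7=C11 alkene across the ring under divalent palladium, the C11–palladium bond is carbonylated and the C6 hydroxyl captures the acyl group, giving A5.
- For: three bonds, two rings and C7 in one step, with C12 from the carbonylation; A5 is only a methylenation and a few redox steps from the target. In bonds per step and in the length of the endgame it is stronger than the chosen route.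
- Against: the precursor is a ten-membered carbocycle with five stereocentres, an epoxide and a tertiary alcohol, so the medium-ring problem is only moved. A tertiary alcohol adds slowly to a 1,1-disubstituted alkene, and a Lewis-acidic metal invites transannular opening of the epoxide by the same hydroxyl.
- Comparison: the chosen route reaches the medium ring by expanding a six-membered ring and needs no macrocyclisation.

Key step: step 14

Remark on the chemistry: from the key step on, compounds are named with germacrane numbering and the 7,10-ether bridge is written as a 7,10-epoxy prefix; the tetrahydropyrans are named as oxanes.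
Assumption: commercial (R)-linalool of high enantiomeric purity is used.

## Route

Step 1
Reactants: 1 (R)-linalool
Product: 2 (3R)-3,7-dimethyl-3-(triethylsilyloxy)octa-1,6-diene
Conditions: TESOTf, 2,6-lutidine, CH2Cl2, −78 to 0 °C
Reagents that add atoms: triethylsilyl trifluoromethanesulfonate, CC[Si](CC)(CC)OS(=O)(=O)C(F)(F)F
Why: Silyl ether formation at the tertiary hydroxyl with the reactive triflate; the ether should keep this oxygen from opening the later epoxide under titanium catalysis and under the basic olefination.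

Step 2
Reactants: 2 (3R)-3,7-dimethyl-3-(triethylsilyloxy)octa-1,6-diene
Product: 3 (2E,6R)-2,6-dimethyl-6-(triethylsilyloxy)octa-2,7-dien-1-ol
Conditions: SeO2 (cat.), t-BuOOH, CH2Cl2, rt
Reagents that add atoms: tert-butyl hydroperoxide, CC(C)(C)OO
Why: Selenium dioxide allylic oxidation (Riley oxidation: ene reaction then [2,3]-shift) hydroxylates the (E)-methyl group of the trisubstituted alkene; the vinyl group has no allylic hydrogen and should stay untouched.

Step 3
Reactants: 3 (2E,6R)-2,6-dimethyl-6-(triethylsilyloxy)octa-2,7-dien-1-ol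
Product: 4 [(2S,3S)-2-methyl-3-[(3R)-3-methyl-3-(triethylsilyloxy)pent-4-en-1-yl]oxiran-2-yl]methanol
Conditions: Ti(OiPr)4 (cat.), L-(+)-diethyl tartrate (cat.), t-BuOOH, 4 Å MS, CH2Cl2, −20 °C
Reagents that add atoms: tert-butyl hydroperoxide, CC(C)(C)OO
Why: Sharpless asymmetric epoxidation of the primary allylic alcohol; the L-(+)-tartrate complex delivers oxygen to the face that gives the (2S,3S)-epoxide (reagent control), which fixes the future C1 and, after inversion, C10. The vinyl group is not part of a free allylic alcohol and should not react.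

Step 4
Reactants: 4 [(2S,3S)-2-methyl-3-[(3R)-3-methyl-3-(triethylsilyloxy)pent-4-en-1-yl]oxiran-2-yl]methanol
Product: 6 (2R)-4-[(2S,3S)-3-(hydroxymethyl)-3-methyloxiran-2-yl]-2-methyl-2-(triethylsilyloxy)butanal, via secondary ozonide 5 (not isolated)
Conditions: O3, CH2Cl2, −78 °C; then PPh3, −78 °C to rt
Reagents that add atoms: ozone, [O-][O+]=O
Why: Ozonolysis with reductive work-up of the only alkene present; the aldehyde has no α-hydrogen, so the former linalool centre cannot epimerise.

Step 5
Reactants: 6 (2R)-4-[(2S,3S)-3-(hydroxymethyl)-3-methyloxiran-2-yl]-2-methyl-2-(triethylsilyloxy)butanal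
Product: 7 [(2S,3S)-3-[(3R,4E)-5-iodo-3-methyl-3-(triethylsilyloxy)pent-4-en-1-yl]-2-methyloxiran-2-yl]methanol
Conditions: CrCl2, CHI3, THF/1,4-dioxane, 0 °C to rt
Reagents that add atoms: iodoform, IC(I)I
Why: Takai olefination; the geminal dichromium reagent adds to the aldehyde and eliminates to the (E)-iodoalkene. The reagent is aldehyde-selective and should tolerate the epoxide and the free hydroxyl.

Step 6
Reactants: 7 [(2S,3S)-3-[(3R,4E)-5-iodo-3-methyl-3-(triethylsilyloxy)pent-4-en-1-yl]-2-methyloxiran-2-yl]methanol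
Product: 8 (2R,3S)-3-[(3R,4E)-5-iodo-3-methyl-3-(triethylsilyloxy)pent-4-en-1-yl]-2-methyloxirane-2-carbaldehyde
Conditions: Dess–Martin periodinane, NaHCO3, CH2Cl2, 0 °C to rt
Reagents that add atoms: none
Why: Dess–Martin oxidation of the primary alcohol under buffered conditions; the epoxy aldehyde has no α-hydrogen, and the descriptor at the aldehyde-bearing carbon changes only because of the new priority order.

Step 7
Reactants: 8 (2R,3S)-3-[(3R,4E)-5-iodo-3-methyl-3-(triethylsilyloxy)pent-4-en-1-yl]-2-methyloxirane-2-carbaldehyde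
Product: 10 (1E,3R)-5-[(2S,3S)-3-ethenyl-3-methyloxiran-2-yl]-1-iodo-3-methylpent-1-en-3-ol, via silyl-protected vinyl epoxide 9 (not isolated)
Conditions: Ph3PCH3Br, NaN(SiMe3)2, THF, −78 to 0 °C; then n-Bu4NF, THF, rt
Reagents that add atoms: methyltriphenylphosphonium bromide, C[P+](c1ccccc1)(c1ccccc1)c1ccccc1.[Br-]
Why: Wittig methylenation of the non-enolisable aldehyde, then fluoride cleavage of the silyl ether; this frees the tertiary hydroxyl only after all strongly basic steps.

Step 8
Reactants: 10 (1E,3R)-5-[(2S,3S)-3-ethenyl-3-methyloxiran-2-yl]-1-iodo-3-methylpent-1-en-3-ol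
Product: 11 (2R,3S,6R)-2-ethenyl-6-[(E)-2-iodoethenyl]-2,6-dimethyloxan-3-ol
Conditions: CSA (cat.), CH2Cl2, −40 to 0 °C
Reagents that add atoms: none
Why: Acid-catalysed hydroxy-epoxide cyclisation; the vinyl group stabilises positive charge at the tertiary allylic epoxide carbon, so the tertiary hydroxyl attacks there (6-endo) with inversion rather than at the secondary carbon (5-exo). This sets C10 and places the C10 methyl cis to the new C1 hydroxyl.

Step 9
Reactants: 11 (2R,3S,6R)-2-ethenyl-6-[(E)-2-iodoethenyl]-2,6-dimethyloxan-3-ol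
Product: 12 (2R,3S,6R)-3-(tert-butyldimethylsilyloxy)-2-ethenyl-6-[(E)-2-iodoethenyl]-2,6-dimethyloxane
Conditions: TBSOTf, 2,6-lutidine, CH2Cl2, −78 to 0 °C
Reagents that add atoms: tert-butyldimethylsilyl trifluoromethanesulfonate, CC(C)(C)[Si](C)(C)OS(=O)(=O)C(F)(F)F
Why: Silylation of the hindered secondary alcohol; the C1 oxygen stays masked until the last two steps, so no carbonyl oxygen is near either carbenoid.

Step 10
Reactants: 12 (2R,3S,6R)-3-(tert-butyldimethylsilyloxy)-2-ethenyl-6-[(E)-2-iodoethenyl]-2,6-dimethyloxane; 13 4-methoxybenzyl alcohol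
Product: 14 (2R,3S,6R)-3-(tert-butyldimethylsilyloxy)-2-ethenyl-6-[(E)-2-(4-methoxybenzyloxy)ethenyl]-2,6-dimethyloxane
Conditions: CuI (cat.), 3,4,7,8-tetramethyl-1,10-phenanthroline (cat.), Cs2CO3, toluene, 80 °C
Reagents that add atoms: none
Why: Copper-catalysed Ullmann-type C–O coupling of an alkenyl iodide with an alcohol; it proceeds with retention at the alkene, so the (E)-iodide should give the (E)-enol ether. The base-stable silyl ether and terminal alkene are not affected.

Step 11
Reactants: 14 (2R,3S,6R)-3-(tert-butyldimethylsilyloxy)-2-ethenyl-6-[(E)-2-(4-methoxybenzyloxy)ethenyl]-2,6-dimethyloxane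
Product: 16 2-[(2R,3S,6R)-3-(tert-butyldimethylsilyloxy)-6-[(E)-2-(4-methoxybenzyloxy)ethenyl]-2,6-dimethyloxan-2-yl]ethanol, via B-alkyl-9-BBN adduct 15 (not isolated)
Conditions: 9-BBN, THF, 0 °C to rt; then NaOH, H2O2, 0 °C
Reagents that add atoms: hydrogen peroxide, OO
Why: Hydroboration–oxidation; 9-BBN adds anti-Markovnikov to the monosubstituted alkene far faster than to the 1,2-disubstituted enol ether that carries a tertiary alkyl group, and the basic peroxide work-up leaves the enol ether intact.

Step 12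
Reactants: 16 2-[(2R,3S,6R)-3-(tert-butyldimethylsilyloxy)-6-[(E)-2-(4-methoxybenzyloxy)ethenyl]-2,6-dimethyloxan-2-yl]ethanol
Product: 17 2-[(2R,3S,6R)-3-(tert-butyldimethylsilyloxy)-6-[(E)-2-(4-methoxybenzyloxy)ethenyl]-2,6-dimethyloxan-2-yl]acetic acid
Conditions: n-Pr4N[RuO4] (TPAP, cat.), NMO·H2O, MeCN, rt; isolated as the triethylammonium salt
Reagents that add atoms: N-methylmorpholine N-oxide monohydrate, C[N+]1([O-])CCOCC1.O
Why: Ley–Griffith oxidation run with the hydrated co-oxidant, which carries the alcohol through the aldehyde hydrate to the acid under non-acidic conditions that the enol ether should survive.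

Step 13
Reactants: 17 2-[(2R,3S,6R)-3-(tert-butyldimethylsilyloxy)-6-[(E)-2-(4-methoxybenzyloxy)ethenyl]-2,6-dimethyloxan-2-yl]acetic acid
Product: 19 1-diazo-3-[(2R,3S,6R)-3-(tert-butyldimethylsilyloxy)-6-[(E)-2-(4-methoxybenzyloxy)ethenyl]-2,6-dimethyloxan-2-yl]propan-2-one, via isobutyl carbonic anhydride 18 (not isolated)
Conditions: i-BuOCOCl, Et3N, THF, −15 °C; then CH2N2, Et2O, 0 °C
Reagents that add atoms: diazomethane, C=[N+]=[N-]
Why: Acylation of diazomethane by a mixed carbonic anhydride (first stage of an Arndt–Eistert sequence); base is present throughout, so no acid reaches the enol ether.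

Step 14
Reactants: 19 1-diazo-3-[(2R,3S,6R)-3-(tert-butyldimethylsilyloxy)-6-[(E)-2-(4-methoxybenzyloxy)ethenyl]-2,6-dimethyloxan-2-yl]propan-2-one
Product: 21 (1S,4Z,6R,7R,10R)-1-(tert-butyldimethylsilyloxy)-6-(4-methoxybenzyloxy)-4,10-dimethyl-7,10-epoxycyclodec-4-en-8-one, via bicyclic oxonium ylide 20 (not isolated)
Conditions: Cu(hfacac)2 (copper bis(hexafluoroacetylacetonate), cat.), CH2Cl2, reflux, slow addition of 19
Reagents that add atoms: none
Why: The copper catalyst converts the diazoketone into an electrophilic carbenoid at C7, and a lone pair of the pyran oxygen captures it in a five-membered closure (5-exo attack of oxygen on the carbenoid carbon) to give the cis-fused oxonium ylide 20. A suprafacial [2,3]-sigmatropic shift through a five-membered envelope (C7, O, C4, C5, C6) then joins C7 to C6 while the weak tertiary allylic O–C4 bond breaks; the tetrahydrofuranone is the ylide ring itself and the six-membered ring grows by three atoms into the oxonene (ring expansion, not end-to-end cyclisation). The closest known reaction type is the copper-catalysed oxonium ylide formation and [2,3]-rearrangement of vinyl-substituted tetrahydropyranyl diazoketones to 11-oxabicyclo[6.2.1]undecenones. C7 is controlled by the bicyclic ylide: C6 can only be delivered to the face of the five-membered ring that carries the pyran carbons, so C6 and C1 end up cis on the furanone. C6 is controlled by the (E)-enol ether: in the envelope in which the furanone ring lies exo to the allyl unit the 4-methoxybenzyloxy group points outward, syn to H7, and the (6R) ether results. The same exo envelope places C3 cis to C6 and gives the Z alkene; it is open to 19 because the diazoacetonyl arm and the alkoxyvinyl group are cis on the pyran, and copper is the metal expected to favour it. The step needs ylide formation to win over C–H insertion at C1–H and over cyclopropanation of the enol ether; the copper carbenoid (poor at C–H insertion), the five-membered ylide closure against a seven-membered cyclopropanation, and the C1 silyl ether (no carbonyl ylide) should secure this.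

Step 15
Reactants: 21 (1S,4Z,6R,7R,10R)-1-(tert-butyldimethylsilyloxy)-6-(4-methoxybenzyloxy)-4,10-dimethyl-7,10-epoxycyclodec-4-en-8-one
Product: 22 (1S,4Z,6R,7R,10R)-1-(tert-butyldimethylsilyloxy)-6-hydroxy-4,10-dimethyl-7,10-epoxycyclodec-4-en-8-one
Conditions: DDQ, CH2Cl2/pH 7 buffer, 0 °C
Reagents that add atoms: none
Why: Oxidative cleavage of the 4-methoxybenzyl ether under neutral conditions; base is avoided because the β-oxygenated ketone would eliminate or undergo retro-aldol opening.

Step 16
Reactants: 22 (1S,4Z,6R,7R,10R)-1-(tert-butyldimethylsilyloxy)-6-hydroxy-4,10-dimethyl-7,10-epoxycyclodec-4-en-8-one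
Product: 23 (1S,4Z,6R,7S,8S,10R)-1-(tert-butyldimethylsilyloxy)-4,10-dimethyl-7,10-epoxycyclodec-4-ene-6,8-diol
Conditions: Me4NBH(OAc)3, MeCN/AcOH, −30 to −20 °C
Reagents that add atoms: none
Why: Evans–Saksena reduction; the borohydride exchanges onto the C6 hydroxyl and transfers hydride within the molecule. C6 stands on one face of the furanone and the C7–C8 bond is locked in the ring, so hydride can reach C8 only from that face: the new hydroxyl is trans to C6 and cis to H7 (C8 S).

Step 17
Reactants: 23 (1S,4Z,6R,7S,8S,10R)-1-(tert-butyldimethylsilyloxy)-4,10-dimethyl-7,10-epoxycyclodec-4-ene-6,8-diol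
Product: 24 (1S,4R,5S,6S,7S,8S,10R)-1-(tert-butyldimethylsilyloxy)-4,10-dimethyl-4,5:7,10-diepoxycyclodecane-6,8-diol
Conditions: VO(acac)2 (cat.), t-BuOOH, CH2Cl2, 0 °C to rt
Reagents that add atoms: tert-butyl hydroperoxide, CC(C)(C)OO
Why: Vanadium-catalysed hydroxyl-directed epoxidation; the C6 vanadate delivers oxygen to the outer face of the Z alkene through a small O–C6–C5=C4 dihedral, which in medium-ring cis-allylic alcohols gives the cis-epoxy alcohol, here (4R,5S). The C8 hydroxyl is three carbons from the alkene and should not compete.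

Step 18
Reactants: 24 (1S,4R,5S,6S,7S,8S,10R)-1-(tert-butyldimethylsilyloxy)-4,10-dimethyl-4,5:7,10-diepoxycyclodecane-6,8-diol; 25 methacrylic anhydride
Product: 26 (1S,4R,5S,6S,7R,8S,10R)-1-(tert-butyldimethylsilyloxy)-6-hydroxy-4,10-dimethyl-4,5:7,10-diepoxycyclodecan-8-yl 2-methylprop-2-enoate
Conditions: Et3N, DMAP (cat.), CH2Cl2, −40 to −20 °C
Reagents that add atoms: none
Why: Site-selective esterification; the C8 hydroxyl sits on the open face of the five-membered ring next to a methylene group, whereas the C6 hydroxyl is flanked by the bridgehead and the epoxide and is deactivated by two β-oxygens, so a limiting amount of anhydride at low temperature should acylate O8.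

Step 19
Reactants: 26 (1S,4R,5S,6S,7R,8S,10R)-1-(tert-butyldimethylsilyloxy)-6-hydroxy-4,10-dimethyl-4,5:7,10-diepoxycyclodecan-8-yl 2-methylprop-2-enoate; 27 bromoacetyl bromide
Product: 28 (1S,4R,5S,6S,7S,8S,10R)-6-(bromoacetoxy)-1-(tert-butyldimethylsilyloxy)-4,10-dimethyl-4,5:7,10-diepoxycyclodecan-8-yl 2-methylprop-2-enoate
Conditions: NaHCO3, MeCN, 0 °C
Reagents that add atoms: none
Why: Acylation of the remaining hindered hydroxyl by the very reactive acyl bromide under weakly basic conditions that should not trigger acyl migration.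

Step 20
Reactants: 28 (1S,4R,5S,6S,7S,8S,10R)-6-(bromoacetoxy)-1-(tert-butyldimethylsilyloxy)-4,10-dimethyl-4,5:7,10-diepoxycyclodecan-8-yl 2-methylprop-2-enoate
Product: 29 (1S,4R,5S,6S,7S,8S,10R)-1-(tert-butyldimethylsilyloxy)-6-(diazoacetoxy)-4,10-dimethyl-4,5:7,10-diepoxycyclodecan-8-yl 2-methylprop-2-enoate
Conditions: TsNHNHTs, DBU, THF, 0 °C
Reagents that add atoms: N,N′-ditosylhydrazine, Cc1ccc(cc1)S(=O)(=O)NNS(=O)(=O)c1ccc(C)cc1
Why: Diazo ester synthesis from a bromoacetate: N-alkylation of the bis-sulfonyl hydrazide and two base-induced losses of sulfinate; the conditions are brief and cold and should spare the epoxide and the methacrylate.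

Step 21
Reactants: 29 (1S,4R,5S,6S,7S,8S,10R)-1-(tert-butyldimethylsilyloxy)-6-(diazoacetoxy)-4,10-dimethyl-4,5:7,10-diepoxycyclodecan-8-yl 2-methylprop-2-enoate
Product: 30 (1S,4R,5S,6R,7S,8S,10R)-1-(tert-butyldimethylsilyloxy)-4,5:7,10-diepoxy-8-(methacryloyloxy)-13-norgermacrano-12,6-lactone
Conditions: Rh2(acam)4 (dirhodium tetraacetamidate, cat.), CH2Cl2, reflux, slow addition of 29
Reagents that add atoms: none
Why: Intramolecular C–H insertion of the rhodium carbenoid into C7–H, which is 1,5 to the carbene carbon, tertiary and activated by the ring ether oxygen; the carboxamidate ligands make the carbenoid selective for insertion over ylide formation at the epoxide or ether oxygen. The three-centre insertion goes with retention, so C11 takes the place of H7 (C7 S).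

Step 22
Reactants: 30 (1S,4R,5S,6R,7S,8S,10R)-1-(tert-butyldimethylsilyloxy)-4,5:7,10-diepoxy-8-(methacryloyloxy)-13-norgermacrano-12,6-lactone
Product: 33 (1S,4R,5S,6R,7S,8S,10R)-1-(tert-butyldimethylsilyloxy)-4,5:7,10-diepoxy-8-(methacryloyloxy)germacr-11(13)-eno-12,6-lactone, via Mannich base 31 (not isolated), via trimethylammonium iodide 32 (not isolated)
Conditions: LiN(SiMe3)2, THF, −78 °C; CH2=NMe2 I, −78 to −20 °C; then MeI, CH2Cl2, rt; then NaHCO3 (aq.)
Reagents that add atoms: N,N-dimethylmethyleneiminium iodide (Eschenmoser's salt), C=[N+](C)C.[I-]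
Why: α-Methylenation of the lactone by Mannich reaction of its lithium enolate, quaternisation and elimination; at −78 °C the enolate should be trapped by the iminium salt faster than it expels the β-ether oxygen at C7 or adds to the methacrylate.

Step 23
Reactants: 33 (1S,4R,5S,6R,7S,8S,10R)-1-(tert-butyldimethylsilyloxy)-4,5:7,10-diepoxy-8-(methacryloyloxy)germacr-11(13)-eno-12,6-lactone
Product: 34 (1S,4R,5S,6R,7S,8S,10R)-4,5:7,10-diepoxy-1-hydroxy-8-(methacryloyloxy)germacr-11(13)-eno-12,6-lactone
Conditions: HF·pyridine, pyridine, THF, 0 °C to rt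
Reagents that add atoms: none
Why: Fluoride cleavage of the silyl ether under buffered, non-basic conditions; the two Michael acceptors are not exposed to alkoxide, and the epoxide, which sits next to the electron-poor lactone carbinol, should tolerate the buffered reagent.

Step 24
Reactants: 34 (1S,4R,5S,6R,7S,8S,10R)-4,5:7,10-diepoxy-1-hydroxy-8-(methacryloyloxy)germacr-11(13)-eno-12,6-lactone
Product: 35 (4R,5S,6R,7S,8S,10R)-4,5:7,10-diepoxy-8-(methacryloyloxy)-1-oxogermacr-11(13)-eno-12,6-lactone (CNP0241021.1)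
Conditions: Dess–Martin periodinane, NaHCO3, CH2Cl2, rt
Reagents that add atoms: none
Why: Dess–Martin oxidation of the secondary alcohol to the C1 ketone under neutral buffered conditions; no stereocentre is adjacent to an enolisable position that could be lost.

## Compound list

1 | (R)-linalool, (3R)-3,7-dimethylocta-1,6-dien-3-ol | C=C[C@](C)(O)CCC=C(C)C | starting material
2 | (3R)-3,7-dimethyl-3-(triethylsilyloxy)octa-1,6-diene | C=C[C@](C)(O[Si](CC)(CC)CC)CCC=C(C)C | intermediate
3 | (2E,6R)-2,6-dimethyl-6-(triethylsilyloxy)octa-2,7-dien-1-ol | C=C[C@](C)(O[Si](CC)(CC)CC)CC/C=C(\C)CO | intermediate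
4 | [(2S,3S)-2-methyl-3-[(3R)-3-methyl-3-(triethylsilyloxy)pent-4-en-1-yl]oxiran-2-yl]methanol | OC[C@]1(C)O[C@H]1CC[C@@](C)(O[Si](CC)(CC)CC)C=C | intermediate
5 | secondary ozonide (1,2,4-trioxolane) at the vinyl group of 4 | OC[C@]1(C)O[C@H]1CC[C@@](C)(O[Si](CC)(CC)CC)C1OCOO1 | intermediate (not isolated)
6 | (2R)-4-[(2S,3S)-3-(hydroxymethyl)-3-methyloxiran-2-yl]-2-methyl-2-(triethylsilyloxy)butanal | OC[C@]1(C)O[C@H]1CC[C@@](C)(O[Si](CC)(CC)CC)C=O | intermediate
7 | [(2S,3S)-3-[(3R,4E)-5-iodo-3-methyl-3-(triethylsilyloxy)pent-4-en-1-yl]-2-methyloxiran-2-yl]methanol | OC[C@]1(C)O[C@H]1CC[C@@](C)(O[Si](CC)(CC)CC)/C=C/I | intermediate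
8 | (2R,3S)-3-[(3R,4E)-5-iodo-3-methyl-3-(triethylsilyloxy)pent-4-en-1-yl]-2-methyloxirane-2-carbaldehyde | O=C[C@]1(C)O[C@H]1CC[C@@](C)(O[Si](CC)(CC)CC)/C=C/I | intermediate
9 | (2S,3S)-2-ethenyl-3-[(3R,4E)-5-iodo-3-methyl-3-(triethylsilyloxy)pent-4-en-1-yl]-2-methyloxirane | C=C[C@]1(C)O[C@H]1CC[C@@](C)(O[Si](CC)(CC)CC)/C=C/I | intermediate (not isolated)
10 | (1E,3R)-5-[(2S,3S)-3-ethenyl-3-methyloxiran-2-yl]-1-iodo-3-methylpent-1-en-3-ol | C=C[C@]1(C)O[C@H]1CC[C@@](C)(O)/C=C/I | intermediate
11 | (2R,3S,6R)-2-ethenyl-6-[(E)-2-iodoethenyl]-2,6-dimethyloxan-3-ol | C=C[C@@]1(C)O[C@@](C)(/C=C/I)CC[C@@H]1O | intermediate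
12 | (2R,3S,6R)-3-(tert-butyldimethylsilyloxy)-2-ethenyl-6-[(E)-2-iodoethenyl]-2,6-dimethyloxane | C=C[C@@]1(C)O[C@@](C)(/C=C/I)CC[C@@H]1O[Si](C)(C)C(C)(C)C | intermediate
13 | 4-methoxybenzyl alcohol | COc1ccc(CO)cc1 | starting material
14 | (2R,3S,6R)-3-(tert-butyldimethylsilyloxy)-2-ethenyl-6-[(E)-2-(4-methoxybenzyloxy)ethenyl]-2,6-dimethyloxane | C=C[C@@]1(C)O[C@@](C)(/C=C/OCc2ccc(OC)cc2)CC[C@@H]1O[Si](C)(C)C(C)(C)C | intermediate
15 | B-alkyl-9-borabicyclo[3.3.1]nonane adduct of 14 (boron on the terminal carbon of the former vinyl group) | C1CC2CCCC(C1)B2CC[C@@]3(C)O[C@@](C)(/C=C/OCc4ccc(OC)cc4)CC[C@@H]3O[Si](C)(C)C(C)(C)C | intermediate (not isolated)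
16 | 2-[(2R,3S,6R)-3-(tert-butyldimethylsilyloxy)-6-[(E)-2-(4-methoxybenzyloxy)ethenyl]-2,6-dimethyloxan-2-yl]ethanol | OCC[C@@]1(C)O[C@@](C)(/C=C/OCc2ccc(OC)cc2)CC[C@@H]1O[Si](C)(C)C(C)(C)C | intermediate
17 | 2-[(2R,3S,6R)-3-(tert-butyldimethylsilyloxy)-6-[(E)-2-(4-methoxybenzyloxy)ethenyl]-2,6-dimethyloxan-2-yl]acetic acid | OC(=O)C[C@@]1(C)O[C@@](C)(/C=C/OCc2ccc(OC)cc2)CC[C@@H]1O[Si](C)(C)C(C)(C)C | intermediate
18 | mixed isobutyl carbonic anhydride of 17 | CC(C)COC(=O)OC(=O)C[C@@]1(C)O[C@@](C)(/C=C/OCc2ccc(OC)cc2)CC[C@@H]1O[Si](C)(C)C(C)(C)C | intermediate (not isolated)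
19 | 1-diazo-3-[(2R,3S,6R)-3-(tert-butyldimethylsilyloxy)-6-[(E)-2-(4-methoxybenzyloxy)ethenyl]-2,6-dimethyloxan-2-yl]propan-2-one | [N-]=[N+]=CC(=O)C[C@@]1(C)O[C@@](C)(/C=C/OCc2ccc(OC)cc2)CC[C@@H]1O[Si](C)(C)C(C)(C)C | intermediate (precursor of the key step)
20 | cis-fused bicyclic oxonium ylide (pyran oxygen bonded to C7 of a 3-oxotetrahydrofuran ring, carbanion at C7) | O=C1C[C@@]2(C)[O+]([CH-]1)[C@@](C)(/C=C/OCc1ccc(OC)cc1)CC[C@@H]2O[Si](C)(C)C(C)(C)C | intermediate (not isolated)
21 | (1S,4Z,6R,7R,10R)-1-(tert-butyldimethylsilyloxy)-6-(4-methoxybenzyloxy)-4,10-dimethyl-7,10-epoxycyclodec-4-en-8-one | O=C1C[C@@]2(C)O[C@@H]1[C@H](OCc1ccc(OC)cc1)/C=C(C)\CC[C@@H]2O[Si](C)(C)C(C)(C)C | intermediate (product of the key step)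
22 | (1S,4Z,6R,7R,10R)-1-(tert-butyldimethylsilyloxy)-6-hydroxy-4,10-dimethyl-7,10-epoxycyclodec-4-en-8-one | O=C1C[C@@]2(C)O[C@@H]1[C@H](O)/C=C(C)\CC[C@@H]2O[Si](C)(C)C(C)(C)C | intermediate
23 | (1S,4Z,6R,7S,8S,10R)-1-(tert-butyldimethylsilyloxy)-4,10-dimethyl-7,10-epoxycyclodec-4-ene-6,8-diol | O[C@H]1C[C@@]2(C)O[C@@H]1[C@H](O)/C=C(C)\CC[C@@H]2O[Si](C)(C)C(C)(C)C | intermediate
24 | (1S,4R,5S,6S,7S,8S,10R)-1-(tert-butyldimethylsilyloxy)-4,10-dimethyl-4,5:7,10-diepoxycyclodecane-6,8-diol | O[C@H]1C[C@@]2(C)O[C@@H]1[C@H](O)[C@@H]1O[C@]1(C)CC[C@@H]2O[Si](C)(C)C(C)(C)C | intermediate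
25 | methacrylic anhydride | C=C(C)C(=O)OC(=O)C(C)=C | starting material
26 | (1S,4R,5S,6S,7R,8S,10R)-1-(tert-butyldimethylsilyloxy)-6-hydroxy-4,10-dimethyl-4,5:7,10-diepoxycyclodecan-8-yl 2-methylprop-2-enoate | C=C(C)C(=O)O[C@H]1C[C@@]2(C)O[C@@H]1[C@H](O)[C@@H]1O[C@]1(C)CC[C@@H]2O[Si](C)(C)C(C)(C)C | intermediate
27 | bromoacetyl bromide | BrCC(Br)=O | starting material
28 | (1S,4R,5S,6S,7S,8S,10R)-6-(bromoacetoxy)-1-(tert-butyldimethylsilyloxy)-4,10-dimethyl-4,5:7,10-diepoxycyclodecan-8-yl 2-methylprop-2-enoate | C=C(C)C(=O)O[C@H]1C[C@@]2(C)O[C@@H]1[C@H](OC(=O)CBr)[C@@H]1O[C@]1(C)CC[C@@H]2O[Si](C)(C)C(C)(C)C | intermediate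
29 | (1S,4R,5S,6S,7S,8S,10R)-1-(tert-butyldimethylsilyloxy)-6-(diazoacetoxy)-4,10-dimethyl-4,5:7,10-diepoxycyclodecan-8-yl 2-methylprop-2-enoate | C=C(C)C(=O)O[C@H]1C[C@@]2(C)O[C@@H]1[C@H](OC(=O)C=[N+]=[N-])[C@@H]1O[C@]1(C)CC[C@@H]2O[Si](C)(C)C(C)(C)C | intermediate
30 | (1S,4R,5S,6R,7S,8S,10R)-1-(tert-butyldimethylsilyloxy)-4,5:7,10-diepoxy-8-(methacryloyloxy)-13-norgermacrano-12,6-lactone | C=C(C)C(=O)O[C@H]1C[C@@]2(C)O[C@@]13CC(=O)O[C@@H]3[C@@H]1O[C@]1(C)CC[C@@H]2O[Si](C)(C)C(C)(C)C | intermediate
31 | 13-(dimethylamino) Mannich base of 30 (C11 epimers) | C=C(C)C(=O)O[C@H]1C[C@@]2(C)O[C@@]13C(CN(C)C)C(=O)O[C@@H]3[C@@H]1O[C@]1(C)CC[C@@H]2O[Si](C)(C)C(C)(C)C | intermediate (not isolated)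
32 | 13-(trimethylammonio) iodide from 31 | C=C(C)C(=O)O[C@H]1C[C@@]2(C)O[C@@]13C(C[N+](C)(C)C)C(=O)O[C@@H]3[C@@H]1O[C@]1(C)CC[C@@H]2O[Si](C)(C)C(C)(C)C.[I-] | intermediate (not isolated)
33 | (1S,4R,5S,6R,7S,8S,10R)-1-(tert-butyldimethylsilyloxy)-4,5:7,10-diepoxy-8-(methacryloyloxy)germacr-11(13)-eno-12,6-lactone | C=C(C)C(=O)O[C@H]1C[C@@]2(C)O[C@@]13C(=C)C(=O)O[C@@H]3[C@@H]1O[C@]1(C)CC[C@@H]2O[Si](C)(C)C(C)(C)C | intermediate
34 | (1S,4R,5S,6R,7S,8S,10R)-4,5:7,10-diepoxy-1-hydroxy-8-(methacryloyloxy)germacr-11(13)-eno-12,6-lactone | C=C(C)C(=O)O[C@H]1C[C@@]2(C)O[C@@]13C(=C)C(=O)O[C@@H]3[C@@H]1O[C@]1(C)CC[C@@H]2O | intermediate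
35 | (4R,5S,6R,7S,8S,10R)-4,5:7,10-diepoxy-8-(methacryloyloxy)-1-oxogermacr-11(13)-eno-12,6-lactone (CNP0241021.1) | C=C(C)C(=O)O[C@H]1C[C@@]2(C)O[C@@]13C(=C)C(=O)O[C@@H]3[C@@H]1O[C@]1(C)CCC2=O | target

## Step count and least certain steps

Total: 24 steps. Longest linear sequence: 24 steps from (R)-linalool 1 (13, 25 and 27 are purchased).

**Step 14 (key step).** The most likely failure is loss of stereochemical fidelity at C6. The O–C4 bond is tertiary and allylic and the terminus is a donor-substituted alkene, so the shift may become partly stepwise (allyl cation/enolate pair) and give the C6 epimer; the electron-rich enol ether may also intercept the carbenoid. Fallback: the fallback sets out from 19 and returns at 23; it takes the C6 configuration from a reagent-controlled reduction instead of the pericyclic step. If the rearrangement gives mainly the C6-epimeric bicyclic ether F1, DDQ cleavage gives the epimeric hydroxy ketone F2. Me4NBH(OAc)3 still reduces C8 from the face of C6 and gives the epimeric diol F3. MnO2 oxidises only the allylic C6 hydroxyl, giving hydroxy enone F4. Corey–Bakshi–Shibata reduction (the 2-methyl-CBS-oxazaborolidine antipode that delivers the (6R) alcohol, BH3·SMe2; the branched C7 arm taken as the larger group) then gives 23.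

**Step 21 (C–H insertion).** The carbenoid may be captured by the epoxide or ether oxygen (ylide formation, then deoxygenation or a 1,2-shift), or insertion may be slow because C7–H is flanked by two acyloxy-bearing carbons. Fallback: the fallback sets out from 24 and returns at 33; it makes C7–H more electron-rich and changes the carbenoid class and the methylenation. Site-selective silylation (TESCl, imidazole) gives the 8-O-triethylsilyl ether F5. Esterification with diethylphosphonoacetic acid (DCC, DMAP) gives phosphonoacetate F6, and diazo transfer (p-acetamidobenzenesulfonyl azide, DBU) gives diazophosphonoacetate F7. Rh2(OAc)4 in hot 1,2-dichloroethane gives the α-phosphono lactone F8. Horner–Wadsworth–Emmons reaction with aqueous formaldehyde and K2CO3 gives the methylene lactone F9 without a lithium enolate. PPTS in methanol removes the triethylsilyl group to give alcohol F10, and 25 with DMAP gives 33.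

**Step 18 (site-selective acylation).** The two secondary hydroxyls may be discriminated poorly, or the acyl group may migrate between O8 and O6. Fallback: the fallback sets out from 22 and returns at 29; the two oxygens are differentiated by the mechanism of the reduction itself. VO(acac)2/t-BuOOH gives the epoxy hydroxy ketone F11. Evans–Tishchenko reduction (SmI2 cat., acetaldehyde) transfers hydride from the C6-bound hemiacetal to the same face of C8 and leaves the 6-O-acetate with a free C8 hydroxyl, F12. 25 with DMAP gives the acetate methacrylate F13. Detrifluoroacetylative diazo transfer (LiN(SiMe3)2 and 2,2,2-trifluoroethyl trifluoroacetate to the trifluoroacetoacetate F14, then methanesulfonyl azide and Et3N) turns the acetate into the diazoacetate 29.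

**Step 17 (epoxidation face).** Facial selectivity may be poor or reversed if the medium ring does not adopt the conformer with the C6 oxygen near the alkene plane. Fallback: the fallback sets out from 23 and returns at 24 without a new compound. The control element is changed from metal-alkoxide delivery to hydrogen-bond-guided peracid attack (m-chloroperbenzoic acid, NaHCO3), which in medium-ring cis-allylic alcohols takes the opposite face to the vanadium reagent.

**Step 11 (hydroboration).** The enol ether may be hydroborated as well if the hindered vinyl group on the quaternary carbon reacts slowly. Fallback: the fallback sets out from 12 and returns at 17; the carboxyl carbon is installed before the enol ether exists. 9-BBN then NaOH/H2O2 on 12 gives the iodoalkenyl alcohol F15. TEMPO/PhI(OAc)2 in aqueous acetonitrile gives acid F16, and Me3SiCHN2 gives methyl ester F17. The copper-catalysed coupling with 13 gives enol ether ester F18, and LiOH gives 17.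

## Further compounds

F1 | step 14 | (1S,4Z,6S,7R,10R)-1-(tert-butyldimethylsilyloxy)-6-(4-methoxybenzyloxy)-4,10-dimethyl-7,10-epoxycyclodec-4-en-8-one (C6 epimer of 21) | O=C1C[C@@]2(C)O[C@@H]1[C@@H](OCc1ccc(OC)cc1)/C=C(C)\CC[C@@H]2O[Si](C)(C)C(C)(C)C
F2 | step 14 | C6 epimer of hydroxy ketone 22 | O=C1C[C@@]2(C)O[C@@H]1[C@@H](O)/C=C(C)\CC[C@@H]2O[Si](C)(C)C(C)(C)C
F3 | step 14 | C6 epimer of diol 23 | O[C@H]1C[C@@]2(C)O[C@@H]1[C@@H](O)/C=C(C)\CC[C@@H]2O[Si](C)(C)C(C)(C)C
F4 | step 14 | 1-(tert-butyldimethylsilyloxy)-8-hydroxy-4,10-dimethyl-7,10-epoxycyclodec-4-en-6-one (4Z; C1, C7, C8, C10 as in 23) | O[C@H]1C[C@@]2(C)O[C@@H]1C(=O)/C=C(C)\CC[C@@H]2O[Si](C)(C)C(C)(C)C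
F5 | step 21 | 8-O-triethylsilyl ether of epoxy diol 24 | CC[Si](CC)(CC)O[C@H]1C[C@@]2(C)O[C@@H]1[C@H](O)[C@@H]1O[C@]1(C)CC[C@@H]2O[Si](C)(C)C(C)(C)C
F6 | step 21 | 6-O-(diethoxyphosphorylacetyl) ester of F5 | CC[Si](CC)(CC)O[C@H]1C[C@@]2(C)O[C@@H]1[C@H](OC(=O)CP(=O)(OCC)OCC)[C@@H]1O[C@]1(C)CC[C@@H]2O[Si](C)(C)C(C)(C)C
F7 | step 21 | 6-O-[diazo(diethoxyphosphoryl)acetyl] ester of F5 | CC[Si](CC)(CC)O[C@H]1C[C@@]2(C)O[C@@H]1[C@H](OC(=O)C(=[N+]=[N-])P(=O)(OCC)OCC)[C@@H]1O[C@]1(C)CC[C@@H]2O[Si](C)(C)C(C)(C)C
F8 | step 21 | 11-(diethoxyphosphoryl)-13-nor lactone with 8-O-triethylsilyl and 1-O-tert-butyldimethylsilyl groups (C11 epimers) | CC[Si](CC)(CC)O[C@H]1C[C@@]2(C)O[C@@]13C(P(=O)(OCC)OCC)C(=O)O[C@@H]3[C@@H]1O[C@]1(C)CC[C@@H]2O[Si](C)(C)C(C)(C)C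
F9 | step 21 | 8-O-triethylsilyl analogue of 33 | CC[Si](CC)(CC)O[C@H]1C[C@@]2(C)O[C@@]13C(=C)C(=O)O[C@@H]3[C@@H]1O[C@]1(C)CC[C@@H]2O[Si](C)(C)C(C)(C)C
F10 | step 21 | 8-hydroxy analogue of 33 | O[C@H]1C[C@@]2(C)O[C@@]13C(=C)C(=O)O[C@@H]3[C@@H]1O[C@]1(C)CC[C@@H]2O[Si](C)(C)C(C)(C)C
F11 | step 18 | 1-(tert-butyldimethylsilyloxy)-6-hydroxy-4,10-dimethyl-4,5:7,10-diepoxycyclodecan-8-one (epoxide of 22) | O=C1C[C@@]2(C)O[C@@H]1[C@H](O)[C@@H]1O[C@]1(C)CC[C@@H]2O[Si](C)(C)C(C)(C)C
F12 | step 18 | 6-O-acetate of epoxy diol 24 | O[C@H]1C[C@@]2(C)O[C@@H]1[C@H](OC(C)=O)[C@@H]1O[C@]1(C)CC[C@@H]2O[Si](C)(C)C(C)(C)C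
F13 | step 18 | 6-O-acetate of methacrylate 26 | C=C(C)C(=O)O[C@H]1C[C@@]2(C)O[C@@H]1[C@H](OC(C)=O)[C@@H]1O[C@]1(C)CC[C@@H]2O[Si](C)(C)C(C)(C)C
F14 | step 18 | 6-O-(4,4,4-trifluoro-3-oxobutanoyl) ester of 26 | C=C(C)C(=O)O[C@H]1C[C@@]2(C)O[C@@H]1[C@H](OC(=O)CC(=O)C(F)(F)F)[C@@H]1O[C@]1(C)CC[C@@H]2O[Si](C)(C)C(C)(C)C
F0 | step 17 | none | none
F15 | step 11 | 2-[(2R,3S,6R)-3-(tert-butyldimethylsilyloxy)-6-[(E)-2-iodoethenyl]-2,6-dimethyloxan-2-yl]ethanol | OCC[C@@]1(C)O[C@@](C)(/C=C/I)CC[C@@H]1O[Si](C)(C)C(C)(C)C
F16 | step 11 | 2-[(2R,3S,6R)-3-(tert-butyldimethylsilyloxy)-6-[(E)-2-iodoethenyl]-2,6-dimethyloxan-2-yl]acetic acid | OC(=O)C[C@@]1(C)O[C@@](C)(/C=C/I)CC[C@@H]1O[Si](C)(C)C(C)(C)C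
F17 | step 11 | methyl ester of F16 | COC(=O)C[C@@]1(C)O[C@@](C)(/C=C/I)CC[C@@H]1O[Si](C)(C)C(C)(C)C
F18 | step 11 | methyl ester of acid 17 | COC(=O)C[C@@]1(C)O[C@@](C)(/C=C/OCc2ccc(OC)cc2)CC[C@@H]1O[Si](C)(C)C(C)(C)C
A1 | alternative 1 | bridged spiro-lactone with Z C4=C5 alkene, C1 ketone, C8 methacrylate and silyloxymethyl group on C11 | C=C(C)C(=O)O[C@H]1C[C@@]2(C)O[C@@]13[C@H](CO[Si](C)(C)C(C)(C)C)C(=O)O[C@@H]3/C=C(C)\CCC2=O
A2 | alternative 1 | primary amide precursor of A1 with a C6 methylene group | C=C(C)C(=O)O[C@H]1C[C@@]2(C)O[C@]1([C@H](CO[Si](C)(C)C(C)(C)C)C(N)=O)C/C=C(C)\CCC2=O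
A3 | alternative 2 | bridged Z-oxonene with C1 dimethyl ketal, C6 4-methoxybenzyl ether and two silyl ethers | CC(C)(C)[Si](c1ccccc1)(c1ccccc1)O[C@H]1C[C@@]2(C)O[C@]1(C(=C)CO[Si](C)(C)C(C)(C)C)[C@H](OCc1ccc(OC)cc1)/C=C(C)\CCC2(OC)OC
A4 | alternative 2 | ten-membered cyclic sulfone precursor of A3 (sulfur between C4 and C5; C4 epimers) | CC(C)(C)[Si](c1ccccc1)(c1ccccc1)O[C@H]1C[C@@]2(C)O[C@]1(C(=C)CO[Si](C)(C)C(C)(C)C)[C@H](OCc1ccc(OC)cc1)CS(=O)(=O)C(C)CCC2(OC)OC
A5 | alternative 3 | bridged tetrahydrofuran spiro-lactone with 4,5-epoxide, C1 4-methoxybenzyl ether and C8 silyl ether | CC(C)(C)[Si](C)(C)O[C@H]1C[C@@]2(C)O[C@@]13CC(=O)O[C@@H]3[C@@H]1O[C@]1(C)CC[C@H]2OCc1ccc(OC)cc1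
A6 | alternative 3 | 4,5-epoxycyclodecane-6,10-diol precursor of A5 with exocyclic C7 methylene group | CC(C)(C)[Si](C)(C)O[C@H]1C[C@@](C)(O)[C@H](OCc2ccc(OC)cc2)CC[C@@]2(C)O[C@H]2[C@@H](O)C1=C
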